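**Plan**
- Retrosynthetic cuts, in order: the ring-B C–Br/C–Cl pair (anti addition of Br–Cl to an alkene); the exocyclic C=CH2 (from C=O); the bond between the CMe2 carbon and the spiro carbon of ring A; the CH2–CH2 bond of ring A (enolate alkylation); ring B (Diels–Alder).
- Forward: a Diels–Alder reaction builds ring B as an acyl cyclohexadiene; its acetyl CH3 is alkylated with an enantiopure 2-bromo-3-chloro-3-methylbutyl unit; 1,4-hydrosilylation gives a Z enol silane; solvolysis of the tertiary chloride closes ring A onto the enol carbon; methylenation and bromochlorination of ring B follow.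
- Feature used: in ring A the CHBr–CMe2 pair is a masked 2,2-dimethylbromonium ion, and the spiro carbon is the α-carbon of the C=CH2 carbon once that carbon is taken back to C=O. The two are linked through CH2–CH2, so one bromonium/enol cyclisation makes the six-membered ring and joins the two fully substituted carbons.
- Stereochemistry: the ring-A C–Br centre comes from catalytic enantioselective bromochlorination of prenol; the spiro centre is relayed from it in the key step (chair, Br equatorial, Z enol geometry); both ring-B centres are relayed from the spiro centre in one anti addition.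

Key step: step 7

Remark: ring A is the ring with CHBr, CMe2 and C=CH2; ring B is the ring with CHBr and C(CH3)Cl; the ligand enantiomer that gives the (R)-bromochloride in step 1 is assumed to be available.

Step 1
Reactants: 1 3-methylbut-2-en-1-ol (prenol)
Product: 2 (2R)-2-bromo-3-chloro-3-methylbutan-1-ol
Conditions: NBS, ClTi(OiPr)3, chiral tridentate Schiff-base ligand (20 mol %), hexanes, −20 °C
Reagents that add atoms: N-bromosuccinimide O=C1CCC(=O)N1Br; chlorotitanium triisopropoxide ClTi(OiPr)3 CC(C)O[Ti](Cl)(OC(C)C)OC(C)C
Why: Ligand-accelerated, titanium-mediated enantioselective bromochlorination of an allylic alcohol, in which Br+ from NBS and chloride from titanium add anti across the alkene with chloride at the tertiary carbon and the chiral complex selects the alkene face, which sets the C–Br centre that all later centres are relayed from.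

Step 2
Reactants: 2 (2R)-2-bromo-3-chloro-3-methylbutan-1-ol
Product: 3 (2R)-2-bromo-3-chloro-3-methylbutyl trifluoromethanesulfonate
Conditions: Tf2O, 2,6-lutidine, CH2Cl2, −78 °C
Reagents that add atoms: trifluoromethanesulfonic anhydride O=S(=O)(OS(=O)(=O)C(F)(F)F)C(F)(F)F
Why: Standard O-triflation of a primary alcohol at low temperature; the β-bromine retards ionisation of the triflate, so it should survive to the alkylation, and the stereocentre is not touched.

Step 3
Reactants: 4 2-methylbuta-1,3-diene (isoprene); 5 but-3-yn-2-one
Product: 6 1-(4-methylcyclohexa-1,4-dien-1-yl)ethan-1-one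
Conditions: AlCl3 (0.1 equiv), CH2Cl2, −20 °C
Reagents that add atoms: none
Why: Lewis-acid-accelerated Diels–Alder reaction of a 2-substituted diene with an ynone, which follows the "para" orientation and places the methyl group 1,4 to the acyl-bearing carbon of the new ring B.

Step 4
Reactants: 6 1-(4-methylcyclohexa-1,4-dien-1-yl)ethan-1-one
Product: 7 1-(4-methylcyclohexa-1,3-dien-1-yl)ethan-1-one
Conditions: DBU (0.1 equiv), CH2Cl2, rt, under argon
Reagents that add atoms: none
Why: Base-catalysed prototropic isomerisation moves the isolated ring alkene into linear conjugation with the enone (the thermodynamically preferred dienone), which puts the enone β-carbon on the side of ring B that will later carry the CHBr group.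

Step 5
Reactants: 7 1-(4-methylcyclohexa-1,3-dien-1-yl)ethan-1-one; 3 (2R)-2-bromo-3-chloro-3-methylbutyl trifluoromethanesulfonate
Product: 9 (4R)-4-bromo-5-chloro-5-methyl-1-(4-methylcyclohexa-1,3-dien-1-yl)hexan-1-one, via lithium dienolate 8 (not isolated)
Conditions: LiN(iPr)2 (LDA, commercial solution), THF, −78 °C; then 3, −78 to −30 °C
Reagents that add atoms: none
Why: Kinetic deprotonation takes the acetyl methyl group (cross-conjugated α′-enolate 8), and SN2 displacement of the primary triflate joins the two fragments at the future CH2–CH2 bond of ring A without touching the adjacent C–Br centre.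

Step 6
Reactants: 9 (4R)-4-bromo-5-chloro-5-methyl-1-(4-methylcyclohexa-1,3-dien-1-yl)hexan-1-one
Product: 10 {[(1Z,4R)-4-bromo-5-chloro-5-methyl-1-(4-methylcyclohex-3-en-1-ylidene)hexyl]oxy}triethylsilane (O–Si cis to the ring CH2 that lies next to the ring CH=)
Conditions: Et3SiH (1.2 equiv), RhCl(PPh3)3 (2 mol %), benzene, 50 °C
Reagents that add atoms: triethylsilane CC[SiH](CC)CC
Why: Rhodium-catalysed 1,4-hydrosilylation of an enone with a monohydrosilane should pass through the s-cis enone and so place the silyloxy group cis to the former β-carbon, which fixes the Z geometry of the tetrasubstituted enol silane; the disubstituted δ-carbon of the dienone should disfavour 1,6-delivery of hydride.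

Step 7
Reactants: 10 {[(1Z,4R)-4-bromo-5-chloro-5-methyl-1-(4-methylcyclohex-3-en-1-ylidene)hexyl]oxy}triethylsilane
Product: 13 (4R,6R)-4-bromo-5,5,9-trimethylspiro[5.5]undec-8-en-1-one, via ring-A bromonium chloride 11 (not isolated), via silyloxocarbenium chloride 12 (not isolated)
Conditions: (CF3)2CHOH (HFIP), 2,6-di-tert-butyl-4-methylpyridine (0.2 equiv), 0 to 23 °C
Reagents that add atoms: none
Why: In HFIP the tertiary C–Cl bond ionises with anchimeric assistance from the neighbouring bromine to give the enantiopure bromonium ion 11, the tetrasubstituted enol carbon attacks its tertiary carbon anti to bromine to give 12, and chloride removes the silyl group to leave the ketone. The closest known reaction types are the enantiospecific solvolytic bromopolyene cyclisation of vicinal bromochlorides and the tert-alkylation of enol silanes by SN1 electrophiles, which is known to join two fully substituted carbons. Ring A closes in a 6-endo-trig mode with respect to the enol double bond (opening of the bromonium ring at its tertiary carbon with inversion), through a chair in which bromine is equatorial because the new C–C bond must be anti to it. The C–Br centre is carried over unchanged, and the new spiro centre is controlled by that centre together with the Z enol geometry: the ring-B CH2 cis to the chain becomes axial on ring A, so the CH2 next to the ring-B alkene ends equatorial and cis to bromine. The step needs C–C bond formation at a hindered carbon to outrun protodesilylation and proton loss from 11; the high π-nucleophilicity of the enol silane, the six-membered chair and the buffered, non-nucleophilic solvent should secure this. Because silicon and not a proton is lost from 12, the carbonyl group (and later the methylene) is placed without regioisomers.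

Step 8
Reactants: 13 (4R,6R)-4-bromo-5,5,9-trimethylspiro[5.5]undec-8-en-1-one
Product: 14 (2R,6S)-2-bromo-1,1,9-trimethyl-5-methylidenespiro[5.5]undec-8-ene
Conditions: Ph3PCH3Br, KOtBu, toluene, 80 °C
Reagents that add atoms: methyltriphenylphosphonium bromide C[P+](c1ccccc1)(c1ccccc1)c1ccccc1.[Br-]
Why: Wittig methylenation of a hindered ketone with the unstabilised ylide at elevated temperature places the exocyclic methylene exactly at the carbonyl carbon; the equatorial secondary bromide next to a quaternary carbon has no antiperiplanar hydrogen and should resist E2 and SN2 attack.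

Step 9
Reactants: 14 (2R,6S)-2-bromo-1,1,9-trimethyl-5-methylidenespiro[5.5]undec-8-ene
Product: 16 (2R,6S,8S,9S)-2,8-dibromo-9-chloro-1,1,9-trimethyl-5-methylidenespiro[5.5]undecane (target), via ring-B bromonium chloride 15 (not isolated)
Conditions: Bu4NBrCl2 (1.05 equiv), CH2Cl2, −78 °C
Reagents that add atoms: tetrabutylammonium dichlorobromate Bu4NBrCl2 CCCC[N+](CCCC)(CCCC)CCCC.[Cl-].ClBr
Why: Electrophilic anti bromochlorination: the trisubstituted ring-B alkene is more nucleophilic and less hindered than the neopentyl-type exocyclic methylene, Br+ should be taken up on the face anti to the axial ring-A carbon (the C=CH2 carbon) of the spiro centre to give 15, and chloride should open this unsymmetrical ion at the tertiary carbon from the opposite face, which sets both ring-B centres in one event as the trans diequatorial bromochloride.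

**Compound list**
1 | 3-methylbut-2-en-1-ol (prenol) | CC(C)=CCO | starting material
2 | (2R)-2-bromo-3-chloro-3-methylbutan-1-ol | OC[C@@H](Br)C(C)(C)Cl | intermediate
3 | (2R)-2-bromo-3-chloro-3-methylbutyl trifluoromethanesulfonate | FC(F)(F)S(=O)(=O)OC[C@@H](Br)C(C)(C)Cl | intermediate
4 | 2-methylbuta-1,3-diene (isoprene) | C=CC(C)=C | starting material
5 | but-3-yn-2-one | CC(=O)C#C | starting material
6 | 1-(4-methylcyclohexa-1,4-dien-1-yl)ethan-1-one | CC(=O)C1=CCC(C)=CC1 | intermediate
7 | 1-(4-methylcyclohexa-1,3-dien-1-yl)ethan-1-one | CC(=O)C1=CC=C(C)CC1 | intermediate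
8 | lithium 1-(4-methylcyclohexa-1,3-dien-1-yl)ethen-1-olate | [Li]OC(=C)C1=CC=C(C)CC1 | intermediate (not isolated)
9 | (4R)-4-bromo-5-chloro-5-methyl-1-(4-methylcyclohexa-1,3-dien-1-yl)hexan-1-one | CC1=CC=C(CC1)C(=O)CC[C@@H](Br)C(C)(C)Cl | intermediate
10 | {[(1Z,4R)-4-bromo-5-chloro-5-methyl-1-(4-methylcyclohex-3-en-1-ylidene)hexyl]oxy}triethylsilane | CC1=CC/C(=C(\O[Si](CC)(CC)CC)CC[C@@H](Br)C(C)(C)Cl)CC1 | intermediate
11 | ring-A bromonium chloride (2,2-dimethylbromiranium ion formed from 10 by loss of chloride) | CC1=CC/C(=C(\O[Si](CC)(CC)CC)CC[C@H]2[Br+]C2(C)C)CC1.[Cl-] | intermediate (not isolated)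
12 | O-triethylsilyl oxocarbenium chloride of spiro ketone 13 | CC[Si](CC)(CC)[O+]=C1CC[C@@H](Br)C(C)(C)[C@]12CCC(C)=CC2.[Cl-] | intermediate (not isolated)
13 | (4R,6R)-4-bromo-5,5,9-trimethylspiro[5.5]undec-8-en-1-one | O=C1CC[C@@H](Br)C(C)(C)[C@]12CCC(C)=CC2 | intermediate
14 | (2R,6S)-2-bromo-1,1,9-trimethyl-5-methylidenespiro[5.5]undec-8-ene | C=C1CC[C@@H](Br)C(C)(C)[C@]12CCC(C)=CC2 | intermediate
15 | ring-B bromonium chloride of 14 (Br bridging C8 and C9 on the face cis to the CMe2 carbon) | C=C1CC[C@@H](Br)C(C)(C)[C@]12CC[C@@]3(C)[Br+][C@H]3C2.[Cl-] | intermediate (not isolated)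
16 | (2R,6S,8S,9S)-2,8-dibromo-9-chloro-1,1,9-trimethyl-5-methylidenespiro[5.5]undecane | C=C1CC[C@@H](Br)C(C)(C)[C@]12CC[C@](C)(Cl)[C@@H](Br)C2 | target

**Total step count:** 9
**Longest linear sequence:** 7 steps (steps 3 to 9 from isoprene and but-3-yn-2-one; steps 1, 2 and 5 to 9 from prenol are also 7)

**Steps most likely to fail**

Step 7. C–C bond formation at the fully substituted enol carbon may be outrun by protodesilylation of the enol silane in the protic medium, or by proton loss from the bromonium ion to an allylic bromide; the relay of configuration to the spiro centre would then be lost. The fallback sets out from 3 and comes back at 14: ring A is closed first on a less substituted nucleophile, and the spiro centre is made afterwards. The kinetic lithium enolate of commercial hex-5-en-2-one is alkylated with 3 to give (8R)-8-bromo-9-chloro-9-methyldec-1-en-5-one F1. In HFIP, F1 should close the same CMe2–C bond through its enol, since only the enol toward the allyl-bearing carbon can form a six-membered ring; this gives (4R)-4-bromo-3,3-dimethyl-2-(prop-2-en-1-yl)cyclohexan-1-one F2 (both epimers at C2 serve). Acid-catalysed (TfOH) Michael addition of F2 to but-3-en-2-one through the more substituted enol should occur by axial attack trans to the ring bromine, which avoids a 1,3-diaxial contact with it, and give (2R,4R)-4-bromo-3,3-dimethyl-2-(3-oxobutyl)-2-(prop-2-en-1-yl)cyclohexan-1-one F3. Double Wittig methylenation then gives (1R,3S)-1-bromo-2,2-dimethyl-4-methylidene-3-(3-methylbut-3-en-1-yl)-3-(prop-2-en-1-yl)cyclohexane F4, and ring-closing metathesis with the second-generation Grubbs catalyst closes ring B to 14.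

Step 6. Hydride may be delivered 1,6 to the dienone, or the enol-ether geometry may erode through reaction of other conformers; either would scramble the spiro centre in step 7. The fallback sets out from 6 and comes back at 10: the non-conjugated isomer is used, so that no dienone is present and the geometry is read from the ground-state conformer instead. The kinetic enolate of 6 is alkylated with 3 to give (4R)-4-bromo-5-chloro-5-methyl-1-(4-methylcyclohexa-1,4-dien-1-yl)hexan-1-one F5. Ionic 1,4-hydrosilylation (Et3SiH, B(C6F5)3 cat., toluene, −78 °C) should then deliver hydride to the β-carbon of the O-silylated enone in its preferred s-trans form, in which the chain sits next to the vinylic CH and the oxygen next to the ring CH2 beside the isolated ring alkene; this should give the same Z enol silane 10.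

Step 9. Facial selectivity may be poor: bromonium formation is reversible, and the ion on the face syn to the axial ring-A carbon can open trans-diaxially at the tertiary carbon, which would give the isomer epimeric at both ring-B centres; attack on the exocyclic alkene is a lesser risk. The fallback sets out from 14 and comes back at 16, in two operations through a bromohydrin. NBS in aqueous acetone should capture the kinetically preferred bromonium ion (anti to the axial ring-A carbon) irreversibly with water at the tertiary carbon, giving (2R,6S,8S,9S)-2,8-dibromo-1,1,9-trimethyl-5-methylidenespiro[5.5]undecan-9-ol F6. Anhydrous HCl in CH2Cl2 at −20 °C then ionises the tertiary alcohol, the neighbouring bromine bridges from its own face and chloride enters anti to it, so C–O is replaced by C–Cl with retention to give 16.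

**Further compounds**
F1 | step 7 | (8R)-8-bromo-9-chloro-9-methyldec-1-en-5-one | C=CCCC(=O)CC[C@@H](Br)C(C)(C)Cl
F2 | step 7 | (4R)-4-bromo-3,3-dimethyl-2-(prop-2-en-1-yl)cyclohexan-1-one | O=C1CC[C@@H](Br)C(C)(C)C1CC=C
F3 | step 7 | (2R,4R)-4-bromo-3,3-dimethyl-2-(3-oxobutyl)-2-(prop-2-en-1-yl)cyclohexan-1-one | O=C1CC[C@@H](Br)C(C)(C)[C@]1(CC=C)CCC(C)=O
F4 | step 7 | (1R,3S)-1-bromo-2,2-dimethyl-4-methylidene-3-(3-methylbut-3-en-1-yl)-3-(prop-2-en-1-yl)cyclohexane | C=C1CC[C@@H](Br)C(C)(C)[C@]1(CC=C)CCC(C)=C
F5 | step 6 | (4R)-4-bromo-5-chloro-5-methyl-1-(4-methylcyclohexa-1,4-dien-1-yl)hexan-1-one | CC1=CCC(=CC1)C(=O)CC[C@@H](Br)C(C)(C)Cl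
F6 | step 9 | (2R,6S,8S,9S)-2,8-dibromo-1,1,9-trimethyl-5-methylidenespiro[5.5]undecan-9-ol | C=C1CC[C@@H](Br)C(C)(C)[C@]12CC[C@](C)(O)[C@@H](Br)C2
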